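## The problem

The target is a cembrane-type diterpenoid, and cembrane numbering is used throughout: the ring is C1–C14, C15–C17 sit on C1 with C16 as the carboxyl carbon, and C18, C19, C20 sit on C4, C8, C12. Its 14-membered carbocycle is bridged from C1 to C3 by a δ-lactone (O–C16–C15–C1–C2–C3) and carries an 11,12-oxirane, a tertiary alcohol at C4 and a secondary allylic alcohol at C7 beside the C8 exo-methylene. The seven stereocentres (1R, 3R, 4S, 7R, 11S, 12S, 15S) fall into four groups: C1/C15, C3/C4, C11/C12 and C7. Within a group one centre can be tied to the other, but the groups are separated by flexible CH2–CH2 links, so each group needs its own source of chirality. The trisubstituted oxirane, the tertiary alcohol, the epimerisable C15 of the lactone and the allylic alcohol will not survive strong acid, strong base or dissolving metals, so they should appear late. A synthesis therefore has to build the ring at a low oxidation level, with C1/C15 and the C7 carbinol in place, and then oxidise it selectively. What makes this possible is that the lactone oxygen on C3 and the hydroxyl on C4 are anti and C16 lies five atoms from C3: this is the pattern left when a carboxylate opens a 3,4-oxirane of a 3E-alkene at C3 with inversion. The oxirane needed for this is (3S,4S) and the 11,12-oxirane is (11S,12S), so both arise from E-trisubstituted alkenes attacked in the same sense and one chiral oxidant can serve both.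

## Retrosynthesis

**O–Si at C7.** Target 36 is taken back to its triethylsilyl ether 35. The C7 hydroxyl stays masked during the oxidation because a free allylic alcohol could be oxidised by a dioxirane or could direct it to the exo-methylene. The forward step only needs buffered fluoride that leaves the oxirane and lactone alone.

**Four C–O bonds (key cut).** In 35 the lactone C3–O bond, the C4–O bond and both C–O bonds of the 11,12-oxirane are cut, via bis-epoxy acid 34, to the macrocyclic 3E,11E-diene acid 33. The neighbouring cut, the acyl C16–O bond, would leave a 3,4-diol and an oxirane still to be made on a hydroxy acid. The chosen cut removes four stereocentres and three rings at once; 33 keeps only C1, C15 and C7. The forward reaction must epoxidise two ring alkenes on the correct faces, spare the exo-methylene, and lactonise 6-exo at C3.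

**Protecting groups and the C7 centre.** Acid 33 comes from tert-butyl ester alcohol 31 by one silyl triflate operation (via 32). Alcohol 31 comes from enone 30 by reagent-controlled reduction, and 30 from the C7-epimeric alcohols 29. Routing C7 through the ketone makes the ring closure free of any stereochemical demand.

**C7–C8 (ring closure).** Alcohols 29 are opened at the C7–C8 bond to aldehyde 28, which carries a 2-bromoalkene. Closing at a trisubstituted alkene by metathesis would give no control of geometry, and closing by a sulfone carbanion would bring strong base and a later reductive step. The chromium-mediated addition tolerates the ester and both alkenes and is asked only to form a 14-membered ring at high dilution. Aldehyde 28 comes from silyl ether 26 through alcohol 27.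

**C12–C13.** Ester 26 is cut between sp2 C12 and sp3 C13 into vinyl compound 16 and alkenyl iodide 24. The 11E geometry is then carried by 24 and not created in the coupling. The forward B-alkyl Suzuki–Miyaura coupling must hydroborate only the vinyl group of 16 and use only the iodide of 24.

**C2–C3.** Compound 16 is cut between sp3 C2 and sp2 C3 into iodide 14 (as its zinc reagent 15) and alkenyl iodide 4, which carries the 3E geometry. A Negishi coupling is chosen over allylic alkylation of an enolate because it lets C1 be made on a five-carbon piece.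

**C1–C15.** Iodide 14 comes from alcohol 13 and imide 12. Imide 12 is cut at C1–C15 into the dienolate of butenoyl imide 10 and lactate triflate 6. This one bond sets both centres: C1 by the (R)-benzyl oxazolidinone, C15 by inversion of (S)-lactate. The vinyl group on C1 (C14=C13) is the handle for the later coupling.

**Fragments.** Iodide 4 comes from pent-4-yn-1-ol 1 by carboalumination–iodination (3) and silylation. Iodide 24 comes from propargyl bromide 17 and 2,3-dibromopropene 18 through enyne 20, methyl alkyne 22 and hydrozirconation–iodination. Triflate 6 comes from tert-butyl (S)-lactate 5, and imide 10 from but-3-enoic acid 7 and oxazolidinone 8.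

## Roads not taken

**Alternative 1:** The lactone is cut at C15–C16 and C16–O, leading back to divinyl carbinol A1, in which C1 is prochiral and C3/C4 are already set. In the forward step a palladium hydride (Pd(OAc)2, 1,4-bis(diphenylphosphino)butane, CO, H2) adds to one of the two diastereotopic vinyl groups, CO inserts and the C3 hydroxyl captures the acyl group to give vinyl lactone A2.
- Merits: CO serves as C16, C1 and C15 are set without an auxiliary, and the lactone position is certain because the C3 oxygen is there before the ring forms. In these respects it is better than the chosen plan.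
- Weak points: the choice between the vinyl groups rests on 1,3-induction from C3 through an acylpalladium alkoxide chelate, which is poorly charted. The branched hydropalladation needed for the C15 methyl competes with the linear mode and with alkene migration. A2 holds less than half of the skeleton, so the lactone, the protected tertiary alcohol and the epimerisable C15 must be carried through all of the ring construction, and C7 and C11/C12 are not addressed.
- Comparison: the chosen plan sets against it predictable auxiliary control at C1/C15 and an oxidation that comes only after the ring is closed.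

**Alternative 2:** The ring is cut at C3–C4, leading to seco keto aldehyde A3. Low-valent titanium (TiCl3(DME)1.5, Zn(Cu)) couples the C3 aldehyde with the C4 methyl ketone to give macrocyclic diol A4.
- Merits: ring closure and both carbinol centres in one step, a reaction type well established for 14-membered carbocycles, and no need for the 3E-alkene. At the skeleton level this is more convergent than the chosen plan.
- Weak points: four diastereomeric diols are possible and nothing near C3/C4 decides among them. Deoxygenation to the alkene competes. C16 has to travel as a protected alcohol and be oxidised and lactonised afterwards, and the 11,12-epoxidation still has to follow on a ring that now carries a free diol.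
- Comparison: the chosen plan answers with a stereospecific relay in which alkene geometry plus one face choice fixes C3 and C4 together.

**Alternative 3:** The ring is cut at C9–C10, leading to bromo sulfone A5, which already contains the lactone and the C3/C4 oxygens. KN(SiMe3)2 deprotonates the C10 allylic sulfone, which displaces the C9 allylic bromide to give macrocyclic sulfone A6.
- Merits: a proven way to close cembranoid rings, at a bond remote from all stereocentres, with the 3,4-oxidation done earlier on an open chain where reagent control is most reliable. On that point it is as good as or better than the chosen plan.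
- Weak points: the lactone with its acidic C15–H meets a strong base. A reductive desulfonylation must then spare the lactone and the allylic silyl ether. Two more protecting groups are needed, the sequence is longer, and the C11=C12 alkene must still be epoxidised in the ring.
- Comparison: the chosen plan keeps ring assembly at the ester and hydrocarbon level and uses the open-chain oxidation only as its fallback.

Key step: step 19

Remarks: (a) the 14-membered ring of 33 is assumed to be flexible enough at 0 °C for each trisubstituted alkene to present either face, so that the chiral ketone and not the ring decides the face; (b) the CIP descriptor of C1 is S in 12–16 and R from 25 on only because the ranking of its substituents changes; the configuration is the same throughout.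

## Steps

Step 1
Reactants: 1 pent-4-yn-1-ol
Product: 3 (4E)-5-iodo-4-methylpent-4-en-1-ol, via alkenylalane 2 (not isolated)
Conditions: Me3Al, Cp2ZrCl2 (cat.), CH2Cl2, 0 °C to rt; then I2, THF, −30 to 0 °C
Reagents that add atoms: trimethylaluminium, C[Al](C)C; iodine, II
Why: Zirconium-catalysed carboalumination (Negishi) adds methyl and aluminium syn across the terminal alkyne with aluminium on the terminal carbon, and iodinolysis with retention should fix the E geometry of the future C3=C4 alkene.

Step 2
Reactants: 3 (4E)-5-iodo-4-methylpent-4-en-1-ol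
Product: 4 tert-butyl{[(4E)-5-iodo-4-methylpent-4-en-1-yl]oxy}dimethylsilane
Conditions: TBSCl, imidazole, DMF, rt
Reagents that add atoms: tert-butyldimethylsilyl chloride, CC(C)(C)[Si](C)(C)Cl
Why: Standard silylation of a primary alcohol; the ether keeps the C7 oxygen from quenching the zinc reagent of step 8.

Step 3
Reactants: 5 tert-butyl (2S)-2-hydroxypropanoate
Product: 6 tert-butyl (2S)-2-{[(trifluoromethyl)sulfonyl]oxy}propanoate
Conditions: Tf2O, 2,6-lutidine, CH2Cl2, −78 to 0 °C
Reagents that add atoms: trifluoromethanesulfonic anhydride, O=S(=O)(OS(=O)(=O)C(F)(F)F)C(F)(F)F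
Why: O-sulfonylation leaves the C–O bond and hence the S configuration untouched; the hindered base and low temperature should suppress elimination and racemisation.

Step 4
Reactants: 7 but-3-enoic acid; 8 (4R)-4-benzyl-1,3-oxazolidin-2-one
Product: 10 (4R)-4-benzyl-3-(but-3-enoyl)-1,3-oxazolidin-2-one, via mixed pivalic anhydride 9 (not isolated)
Conditions: PivCl, Et3N, THF, −20 °C; then 8, LiCl, −20 °C to rt
Reagents that add atoms: none
Why: N-acylation of the oxazolidinone through the mixed anhydride; any isomerisation to the crotonyl imide is harmless because both imides give the same dienolate in step 5.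

Step 5
Reactants: 10 (4R)-4-benzyl-3-(but-3-enoyl)-1,3-oxazolidin-2-one; 6 tert-butyl (2S)-2-{[(trifluoromethyl)sulfonyl]oxy}propanoate
Product: 12 tert-butyl (2S,3S)-3-{[(4R)-4-benzyl-2-oxo-1,3-oxazolidin-3-yl]carbonyl}-2-methylpent-4-enoate, via sodium dienolate 11 (not isolated)
Conditions: NaN(SiMe3)2, THF, −78 °C; then 6, −78 to −30 °C
Reagents that add atoms: none
Why: Evans-type imide enolate alkylation by SN2 displacement of an α-triflyloxy ester: the sodium-chelated Z-dienolate should react at its α-carbon on the face away from the benzyl group (sets C1), and the triflate is displaced with inversion, so (S)-lactate gives the 15S centre.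

Step 6
Reactants: 12 tert-butyl (2S,3S)-3-{[(4R)-4-benzyl-2-oxo-1,3-oxazolidin-3-yl]carbonyl}-2-methylpent-4-enoate
Product: 13 tert-butyl (2S,3S)-3-(hydroxymethyl)-2-methylpent-4-enoate
Conditions: LiBH4, MeOH (1 equiv), Et2O, 0 °C
Reagents that add atoms: none
Why: Reductive cleavage of the N-acyl oxazolidinone by LiBH4, which should spare the tert-butyl ester; no enolisable intermediate is formed, so C1 and C15 are not at risk.

Step 7
Reactants: 13 tert-butyl (2S,3S)-3-(hydroxymethyl)-2-methylpent-4-enoate
Product: 14 tert-butyl (2S,3S)-3-(iodomethyl)-2-methylpent-4-enoate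
Conditions: I2, PPh3, imidazole, CH2Cl2, 0 °C
Reagents that add atoms: iodine, II
Why: Appel-type iodination of a primary alcohol; kept cold so that the γ-iodo ester does not lactonise.

Step 8
Reactants: 14 tert-butyl (2S,3S)-3-(iodomethyl)-2-methylpent-4-enoate; 4 tert-butyl{[(4E)-5-iodo-4-methylpent-4-en-1-yl]oxy}dimethylsilane
Product: 16 tert-butyl (2S,3S,5E)-9-[(tert-butyldimethylsilyl)oxy]-3-ethenyl-2,6-dimethylnon-5-enoate, via alkylzinc iodide 15 (not isolated)
Conditions: Zn dust (activated), LiCl, THF, 30 °C; then 4, Pd(PPh3)4 (cat.), THF, rt to 45 °C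
Reagents that add atoms: none
Why: Zinc insertion into the primary iodide followed by Negishi sp3–sp2 coupling forms C2–C3 with retention of the E geometry of 4; the ester and the terminal vinyl group are tolerated by the organozinc.

Step 9
Reactants: 17 3-bromoprop-1-yne; 18 2,3-dibromoprop-1-ene
Product: 20 2-bromohex-1-en-5-yne, via allenylmagnesium bromide 19 (not isolated)
Conditions: Mg, HgCl2 (cat.), Et2O, 0 °C; then 18, Et2O, 0 °C to rt
Reagents that add atoms: none
Why: The propargyl/allenyl Grignard reagent couples with the allylic bromide at its propargylic terminus (SN2 and SN2′ on 18 give the same product), while the vinylic bromide is inert.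

Step 10
Reactants: 20 2-bromohex-1-en-5-yne
Product: 22 6-bromohept-6-en-2-yne, via lithium acetylide 21 (not isolated)
Conditions: LiN(iPr)2, THF, −78 °C; then MeI, −78 °C to rt
Reagents that add atoms: iodomethane, CI
Why: Deprotonation of the terminal alkyne and C-methylation of the acetylide; the amide base at −78 °C avoids halogen–metal exchange at the bromoalkene.

Step 11
Reactants: 22 6-bromohept-6-en-2-yne
Product: 24 (2E)-6-bromo-2-iodohepta-2,6-diene, via alkenylzirconocene chloride 23 (not isolated)
Conditions: Cp2Zr(H)Cl (slight excess), THF, rt to 40 °C; then I2, THF, 0 °C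
Reagents that add atoms: iodine, II
Why: Hydrozirconation adds Zr–H syn across the methyl alkyne and, after equilibration, places zirconium on the less hindered methyl-bearing carbon; iodinolysis with retention gives the E-2-iodoalkene that carries the 11E geometry, and the 1,1-disubstituted bromoalkene should react much more slowly.

Step 12
Reactants: 16 tert-butyl (2S,3S,5E)-9-[(tert-butyldimethylsilyl)oxy]-3-ethenyl-2,6-dimethylnon-5-enoate; 24 (2E)-6-bromo-2-iodohepta-2,6-diene
Product: 26 tert-butyl (2S,3R,5E)-3-[(3E)-7-bromo-3-methylocta-3,7-dien-1-yl]-9-[(tert-butyldimethylsilyl)oxy]-2,6-dimethylnon-5-enoate, via B-alkyl-9-BBN 25 (not isolated)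
Conditions: 9-BBN, THF, 0 °C to rt; then 24, PdCl2(dppf) (cat.), AsPh3, Cs2CO3, DMF/H2O, rt
Reagents that add atoms: none
Why: 9-BBN hydroborates only the monosubstituted vinyl group (boron on C13), and the B-alkyl Suzuki–Miyaura coupling forms C12–C13 with retention of the alkene geometry; at room temperature zerovalent palladium should insert into the alkenyl iodide and leave the 2-bromoalkene.

Step 13
Reactants: 26 tert-butyl (2S,3R,5E)-3-[(3E)-7-bromo-3-methylocta-3,7-dien-1-yl]-9-[(tert-butyldimethylsilyl)oxy]-2,6-dimethylnon-5-enoate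
Product: 27 tert-butyl (2S,3R,5E)-3-[(3E)-7-bromo-3-methylocta-3,7-dien-1-yl]-9-hydroxy-2,6-dimethylnon-5-enoate
Conditions: HF·pyridine, pyridine, THF, 0 °C to rt
Reagents that add atoms: none
Why: Fluoride cleavage of the primary silyl ether under non-basic conditions, which avoids dehydrobromination of the bromoalkene and leaves the tert-butyl ester.

Step 14
Reactants: 27 tert-butyl (2S,3R,5E)-3-[(3E)-7-bromo-3-methylocta-3,7-dien-1-yl]-9-hydroxy-2,6-dimethylnon-5-enoate
Product: 28 tert-butyl (2S,3R,5E)-3-[(3E)-7-bromo-3-methylocta-3,7-dien-1-yl]-2,6-dimethyl-9-oxonon-5-enoate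
Conditions: Dess–Martin periodinane, NaHCO3, CH2Cl2, 0 °C to rt
Reagents that add atoms: none
Why: Buffered Dess–Martin oxidation of a primary alcohol to the aldehyde without touching the alkenes or the α-centre of the ester.

Step 15
Reactants: 28 tert-butyl (2S,3R,5E)-3-[(3E)-7-bromo-3-methylocta-3,7-dien-1-yl]-2,6-dimethyl-9-oxonon-5-enoate
Product: 29 tert-butyl (2S)-2-[(1R,3E,11E)-7-hydroxy-4,12-dimethyl-8-methylidenecyclotetradeca-3,11-dien-1-yl]propanoate (C7 epimers; cembrane ring numbering)
Conditions: CrCl2 (excess), NiCl2 (cat.), DMSO/THF, high dilution, rt to 50 °C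
Reagents that add atoms: none
Why: Nozaki–Hiyama–Kishi reaction: nickel inserts into the 2-bromoalkene, the alkenyl group passes to chromium and adds to the aldehyde, closing the 14-membered ring at C7–C8 and creating the exo-methylene allylic alcohol. No control at C7 is expected or needed, since step 16 erases it.

Step 16
Reactants: 29 tert-butyl (2S)-2-[(1R,3E,11E)-7-hydroxy-4,12-dimethyl-8-methylidenecyclotetradeca-3,11-dien-1-yl]propanoate (C7 epimers)
Product: 30 tert-butyl (2S)-2-[(1R,3E,11E)-4,12-dimethyl-8-methylidene-7-oxocyclotetradeca-3,11-dien-1-yl]propanoate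
Conditions: Dess–Martin periodinane, NaHCO3, CH2Cl2, 0 °C
Reagents that add atoms: none
Why: Oxidation of the allylic alcohols brings both C7 epimers to one α-methylene ketone.

Step 17
Reactants: 30 tert-butyl (2S)-2-[(1R,3E,11E)-4,12-dimethyl-8-methylidene-7-oxocyclotetradeca-3,11-dien-1-yl]propanoate
Product: 31 tert-butyl (2S)-2-[(1R,3E,7R,11E)-7-hydroxy-4,12-dimethyl-8-methylidenecyclotetradeca-3,11-dien-1-yl]propanoate
Conditions: (S)-2-methyl-CBS-oxazaborolidine, catecholborane, toluene, −78 °C
Reagents that add atoms: none
Why: Corey–Bakshi–Shibata reduction: the ketone binds to the catalyst with its larger, 2-substituted vinyl flank away from the boron substituent, and hydride transfer from the (S)-catalyst should give the 7R alcohol; catecholborane at low temperature favours 1,2- over 1,4-reduction and does not hydroborate the alkenes.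

Step 18
Reactants: 31 tert-butyl (2S)-2-[(1R,3E,7R,11E)-7-hydroxy-4,12-dimethyl-8-methylidenecyclotetradeca-3,11-dien-1-yl]propanoate
Product: 33 (2S)-2-[(1R,3E,7R,11E)-4,12-dimethyl-8-methylidene-7-[(triethylsilyl)oxy]cyclotetradeca-3,11-dien-1-yl]propanoic acid, via bis-silyl derivative 32 (not isolated)
Conditions: Et3SiOTf, 2,6-lutidine, CH2Cl2, −78 °C to rt; then K2CO3, MeOH/THF/H2O, 0 °C
Reagents that add atoms: triethylsilyl trifluoromethanesulfonate, CC[Si](CC)(CC)OS(=O)(=O)C(F)(F)F
Why: The silyl triflate silylates the C7 alcohol and converts the tert-butyl ester into the silyl ester with loss of isobutene; mild aqueous base then hydrolyses only the silyl ester, which frees the acid without exposing C15 to epimerising conditions.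

Step 19
Reactants: 33 (2S)-2-[(1R,3E,7R,11E)-4,12-dimethyl-8-methylidene-7-[(triethylsilyl)oxy]cyclotetradeca-3,11-dien-1-yl]propanoic acid
Product: 35 7-O-triethylsilyl ether of the target, (1R,3R,4S,7R,11S,12S,15S), via bis-epoxy acid 34 (not isolated)
Conditions: 1,2:4,5-di-O-isopropylidene-β-L-erythro-2,3-hexodiulo-2,6-pyranose (L-fructose-derived ketone), KHSO5 (as 2KHSO5·KHSO4·K2SO4), K2CO3, Bu4NHSO4, MeCN/CH2(OMe)2, aq. Na2B4O7–Na2EDTA buffer (pH 10.5), 0 °C; then aq. NaH2PO4 to pH 5, extraction; PPTS (cat.), CH2Cl2, rt
Reagents that add atoms: potassium peroxymonosulfate, [K+].[O-]S(=O)(=O)OO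
Why: KHSO5 oxidises the ketone to a chiral dioxirane, which transfers oxygen to each electron-rich E-trisubstituted alkene through a spiro transition state; this is the Shi epoxidation, the closest known reaction type, used here twice in one ring and followed by the known acid-induced lactonisation of a 5,6-epoxy acid. Each oxirane closes by concerted oxygen transfer, and the δ-lactone closes 6-exo-tet when the C16 carboxyl attacks C3 of the 3,4-oxirane from the side opposite its C–O bond. C4, C11 and C12 take their S configuration directly from the L-fructose-derived ketone, which attacks both alkenes in the same sense; C3 is first set S by the ketone and then inverted to R in the lactonisation, which also fixes the anti relation of the C3 and C4 oxygens. The step needs face selectivity at two ring alkenes, chemoselectivity against the C8 methylidene, opening of the 3,4- and not the 11,12-oxirane, and attack at C3 and not C4. The first rests on reagent control in a flexible ring; the second on the lower nucleophilicity of a 1,1-disubstituted alkene that also bears an allylic silyloxy group; the third on distance, since the 11,12-oxirane could only be reached through a seven- or eight-membered transition state; the fourth on ring size (six against seven) and on buffered, weakly acidic conditions that keep the opening SN2-like. The (3S,4S)-oxirane is also the one whose opening gives the lactone with C14 and C4 cis and both equatorial, so reagent control and ring strain should work in the same direction.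

Step 20
Reactants: 35 7-O-triethylsilyl ether of the target
Product: 36 (1R,3R,4S,7R,11S,12S,15S)-11,12-epoxy-4,7-dihydroxycembr-8(19)-en-16,3-olide (target)
Conditions: Bu4NF, AcOH, THF, 0 °C
Reagents that add atoms: none
Why: Buffered fluoride cleaves the secondary triethylsilyl ether; at this pH the lactone, the oxirane and the tertiary alcohol should be left unchanged.

## Compound list

1 | pent-4-yn-1-ol | C#CCCCO | starting material
2 | [(1E)-5-(dimethylalumanyloxy)-2-methylpent-1-en-1-yl]dimethylalumane | C[Al](C)/C=C(\C)CCCO[Al](C)C | intermediate (not isolated)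
3 | (4E)-5-iodo-4-methylpent-4-en-1-ol | I/C=C(\C)CCCO | intermediate
4 | tert-butyl{[(4E)-5-iodo-4-methylpent-4-en-1-yl]oxy}dimethylsilane | I/C=C(\C)CCCO[Si](C)(C)C(C)(C)C | intermediate
5 | tert-butyl (2S)-2-hydroxypropanoate | C[C@H](O)C(=O)OC(C)(C)C | starting material
6 | tert-butyl (2S)-2-{[(trifluoromethyl)sulfonyl]oxy}propanoate | C[C@H](OS(=O)(=O)C(F)(F)F)C(=O)OC(C)(C)C | intermediate
7 | but-3-enoic acid | C=CCC(=O)O | starting material
8 | (4R)-4-benzyl-1,3-oxazolidin-2-one | O=C1N[C@H](Cc2ccccc2)CO1 | starting material
9 | but-3-enoic 2,2-dimethylpropanoic anhydride | C=CCC(=O)OC(=O)C(C)(C)C | intermediate (not isolated)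
10 | (4R)-4-benzyl-3-(but-3-enoyl)-1,3-oxazolidin-2-one | C=CCC(=O)N1[C@H](Cc2ccccc2)COC1=O | intermediate
11 | sodium (1Z)-1-[(4R)-4-benzyl-2-oxo-1,3-oxazolidin-3-yl]buta-1,3-dien-1-olate | C=C/C=C(\[O-])N1[C@H](Cc2ccccc2)COC1=O.[Na+] | intermediate (not isolated)
12 | tert-butyl (2S,3S)-3-{[(4R)-4-benzyl-2-oxo-1,3-oxazolidin-3-yl]carbonyl}-2-methylpent-4-enoate | CC(C)(C)OC(=O)[C@@H](C)[C@H](C=C)C(=O)N1[C@H](Cc2ccccc2)COC1=O | intermediate
13 | tert-butyl (2S,3S)-3-(hydroxymethyl)-2-methylpent-4-enoate | CC(C)(C)OC(=O)[C@@H](C)[C@H](C=C)CO | intermediate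
14 | tert-butyl (2S,3S)-3-(iodomethyl)-2-methylpent-4-enoate | CC(C)(C)OC(=O)[C@@H](C)[C@H](C=C)CI | intermediate
15 | [(2S,3S)-4-tert-butoxy-2-ethenyl-3-methyl-4-oxobutyl](iodo)zinc | CC(C)(C)OC(=O)[C@@H](C)[C@H](C=C)C[Zn]I | intermediate (not isolated)
16 | tert-butyl (2S,3S,5E)-9-[(tert-butyldimethylsilyl)oxy]-3-ethenyl-2,6-dimethylnon-5-enoate | CC(C)(C)OC(=O)[C@@H](C)[C@H](C=C)C/C=C(\C)CCCO[Si](C)(C)C(C)(C)C | intermediate
17 | 3-bromoprop-1-yne | C#CCBr | starting material
18 | 2,3-dibromoprop-1-ene | C=C(Br)CBr | starting material
19 | bromo(propa-1,2-dien-1-yl)magnesium | C=C=C[Mg]Br | intermediate (not isolated)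
20 | 2-bromohex-1-en-5-yne | C=C(Br)CCC#C | intermediate
21 | (5-bromohex-5-en-1-yn-1-yl)lithium | [Li]C#CCCC(Br)=C | intermediate (not isolated)
22 | 6-bromohept-6-en-2-yne | CC#CCCC(Br)=C | intermediate
23 | [(2E)-6-bromohepta-2,6-dien-2-yl]chlorobis(cyclopentadienyl)zirconium | C/C(=C\CCC(Br)=C)[Zr](Cl)(C1C=CC=C1)C1C=CC=C1 | intermediate (not isolated)
24 | (2E)-6-bromo-2-iodohepta-2,6-diene | C/C(I)=C\CCC(Br)=C | intermediate
25 | tert-butyl (2S,3R,5E)-3-[2-(9-borabicyclo[3.3.1]nonan-9-yl)ethyl]-9-[(tert-butyldimethylsilyl)oxy]-2,6-dimethylnon-5-enoate | CC(C)(C)OC(=O)[C@@H](C)[C@H](CCB1C2CCCC1CCC2)C/C=C(\C)CCCO[Si](C)(C)C(C)(C)C | intermediate (not isolated)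
26 | tert-butyl (2S,3R,5E)-3-[(3E)-7-bromo-3-methylocta-3,7-dien-1-yl]-9-[(tert-butyldimethylsilyl)oxy]-2,6-dimethylnon-5-enoate | CC(C)(C)OC(=O)[C@@H](C)[C@H](CC/C(C)=C/CCC(Br)=C)C/C=C(\C)CCCO[Si](C)(C)C(C)(C)C | intermediate
27 | tert-butyl (2S,3R,5E)-3-[(3E)-7-bromo-3-methylocta-3,7-dien-1-yl]-9-hydroxy-2,6-dimethylnon-5-enoate | CC(C)(C)OC(=O)[C@@H](C)[C@H](CC/C(C)=C/CCC(Br)=C)C/C=C(\C)CCCO | intermediate
28 | tert-butyl (2S,3R,5E)-3-[(3E)-7-bromo-3-methylocta-3,7-dien-1-yl]-2,6-dimethyl-9-oxonon-5-enoate | CC(C)(C)OC(=O)[C@@H](C)[C@H](CC/C(C)=C/CCC(Br)=C)C/C=C(\C)CCC=O | intermediate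
29 | tert-butyl (2S)-2-[(1R,3E,11E)-7-hydroxy-4,12-dimethyl-8-methylidenecyclotetradeca-3,11-dien-1-yl]propanoate, C7 epimers | C=C1CC/C=C(C)/CC[C@@H]([C@H](C)C(=O)OC(C)(C)C)C/C=C(C)/CCC1O | intermediate
30 | tert-butyl (2S)-2-[(1R,3E,11E)-4,12-dimethyl-8-methylidene-7-oxocyclotetradeca-3,11-dien-1-yl]propanoate | C=C1CC/C=C(C)/CC[C@@H]([C@H](C)C(=O)OC(C)(C)C)C/C=C(C)/CCC1=O | intermediate
31 | tert-butyl (2S)-2-[(1R,3E,7R,11E)-7-hydroxy-4,12-dimethyl-8-methylidenecyclotetradeca-3,11-dien-1-yl]propanoate | C=C1CC/C=C(C)/CC[C@@H]([C@H](C)C(=O)OC(C)(C)C)C/C=C(C)/CC[C@H]1O | intermediate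
32 | triethylsilyl (2S)-2-[(1R,3E,7R,11E)-4,12-dimethyl-8-methylidene-7-[(triethylsilyl)oxy]cyclotetradeca-3,11-dien-1-yl]propanoate | C=C1CC/C=C(C)/CC[C@@H]([C@H](C)C(=O)O[Si](CC)(CC)CC)C/C=C(C)/CC[C@H]1O[Si](CC)(CC)CC | intermediate (not isolated)
33 | (2S)-2-[(1R,3E,7R,11E)-4,12-dimethyl-8-methylidene-7-[(triethylsilyl)oxy]cyclotetradeca-3,11-dien-1-yl]propanoic acid | C=C1CC/C=C(C)/CC[C@@H]([C@H](C)C(=O)O)C/C=C(C)/CC[C@H]1O[Si](CC)(CC)CC | intermediate
34 | (2S)-2-[(1R,3S,4S,7R,11S,12S)-3,4:11,12-diepoxy-4,12-dimethyl-8-methylidene-7-[(triethylsilyl)oxy]cyclotetradecan-1-yl]propanoic acid | C=C1CC[C@@H]2O[C@@]2(C)CC[C@@H]([C@H](C)C(=O)O)C[C@@H]2O[C@@]2(C)CC[C@H]1O[Si](CC)(CC)CC | intermediate (not isolated)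
35 | (1R,3R,4S,7R,11S,12S,15S)-11,12-epoxy-4-hydroxy-7-[(triethylsilyl)oxy]cembr-8(19)-en-16,3-olide | C=C1CC[C@@H]2O[C@@]2(C)CC[C@@H]2C[C@@H](OC(=O)[C@H]2C)[C@@](C)(O)CC[C@H]1O[Si](CC)(CC)CC | intermediate
36 | (1R,3R,4S,7R,11S,12S,15S)-11,12-epoxy-4,7-dihydroxycembr-8(19)-en-16,3-olide (CNP0262409.1) | C=C1CC[C@@H]2O[C@@]2(C)CC[C@@H]2C[C@@H](OC(=O)[C@H]2C)[C@@](C)(O)CC[C@H]1O | target

## Step count and least certain steps

Total: 20 steps. Longest linear sequence: 14 steps (steps 4–8 and 12–20).

**Step 19 (key step).** The most likely failure is poor facial selectivity at one ring alkene, because the 14-membered ring may hold that alkene with only one face open and so override the ketone. Lesser risks are transannular opening of the 11,12-oxirane during the acid stage and some attack at C4. The fallback moves the oxidation before ring closure; it sets out from 27 and returns at 36.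
- The tert-butyl ester of 27 is cleaved with Me3SiOTf/2,6-lutidine and mild aqueous base (the primary silyl ether formed in passing is lost in the same work-up) to give the seco hydroxy acid F1.
- On this open chain both trisubstituted alkenes are free of ring bias, and the same ketone/KHSO5 epoxidation followed by mild acid should give the seco epoxy lactone diol F2.
- Selective oxidation of the primary alcohol (TEMPO, PhI(OAc)2) gives the seco epoxy lactone aldehyde F3, which will sit partly as its lactol.
- CrCl2/NiCl2 closes the ring to the C7-epimeric macrocyclic alcohols F4, and Dess–Martin oxidation gives the macrocyclic enone F5.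
- Reduction of F5 with the (S)-oxazaborolidine and catecholborane gives 36 directly.

**Step 5.** The basic dienolate may eliminate the secondary triflate to the acrylate, or be alkylated at its γ-carbon. The fallback uses a saturated imide enolate and unveils the vinyl group afterwards; it sets out from 8 (and uses 6) and returns at 12.
- γ-Butyrolactone is opened with sodium phenylselenide to 4-(phenylselanyl)butanoic acid F6.
- F6 is attached to 8 through the mixed pivalic anhydride to give the selenide imide F7.
- The sodium enolate of F7 displaces triflate 6 to give the alkylated selenide imide F8.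
- Oxidation with H2O2 and syn-elimination of the selenoxide gives 12.

**Step 15.** Insertion of nickel into a 2-bromoalkene is slower than into an iodide, so intermolecular coupling and aldehyde decomposition may outrun ring closure. The fallback closes the same C7–C8 bond by a nickel-catalysed reductive alkyne–aldehyde cyclisation; it sets out from 27 and returns at 29.
- Dehydrobromination of 27 with Bu4NF·3H2O in DMF at 60 °C gives the enyne alcohol F9, and Dess–Martin oxidation gives the ynal F10.
- Ni(cod)2 with a bulky N-heterocyclic carbene (1,3-bis(2,6-diisopropylphenyl)imidazol-2-ylidene) and Et3SiH at high dilution joins the aldehyde carbon to the internal alkyne carbon, giving the macrocyclic C7-epimeric triethylsilyl ethers F11.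
- Bu4NF converts F11 into 29.

**Step 17.** The catalyst may discriminate poorly between the two flanks of a conformationally mobile ring ketone, and conjugate reduction of the α-methylene ketone may intervene. The fallback avoids the ketone; it sets out from 29 and returns at 31.
- The C7 epimers of 29 are separated; the 7R epimer is 31.
- The (7S)-alcohol F12 is inverted by a Mitsunobu reaction (4-nitrobenzoic acid, PPh3, diisopropyl azodicarboxylate) to the (7R)-4-nitrobenzoate F13.
- Methanolysis of F13 (K2CO3, MeOH), which leaves the tert-butyl ester, gives 31.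

## Further compounds

F1 | step 19 | (2S,3R,5E)-3-[(3E)-7-bromo-3-methylocta-3,7-dien-1-yl]-9-hydroxy-2,6-dimethylnon-5-enoic acid | OC(=O)[C@@H](C)[C@H](CC/C(C)=C/CCC(Br)=C)C/C=C(\C)CCCO
F2 | step 19 | seco epoxy lactone diol: open-chain 16,3-olide with 4-hydroxy, (11S,12S)-oxirane, 7-hydroxy and C8 bromoalkene | C=C(Br)CC[C@@H]1O[C@@]1(C)CC[C@@H]1C[C@@H](OC(=O)[C@H]1C)[C@@](C)(O)CCCO
F3 | step 19 | seco epoxy lactone aldehyde (C7 aldehyde of F2) | C=C(Br)CC[C@@H]1O[C@@]1(C)CC[C@@H]1C[C@@H](OC(=O)[C@H]1C)[C@@](C)(O)CCC=O
F4 | step 19 | C7-epimeric mixture of the target | C=C1CC[C@@H]2O[C@@]2(C)CC[C@@H]2C[C@@H](OC(=O)[C@H]2C)[C@@](C)(O)CCC1O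
F5 | step 19 | 7-oxo analogue of the target (macrocyclic enone) | C=C1CC[C@@H]2O[C@@]2(C)CC[C@@H]2C[C@@H](OC(=O)[C@H]2C)[C@@](C)(O)CCC1=O
F6 | step 5 | 4-(phenylselanyl)butanoic acid | OC(=O)CCC[Se]c1ccccc1
F7 | step 5 | (4R)-4-benzyl-3-[4-(phenylselanyl)butanoyl]-1,3-oxazolidin-2-one | O=C(CCC[Se]c1ccccc1)N1[C@H](Cc2ccccc2)COC1=O
F8 | step 5 | tert-butyl (2S,3S)-3-{[(4R)-4-benzyl-2-oxo-1,3-oxazolidin-3-yl]carbonyl}-2-methyl-5-(phenylselanyl)pentanoate | CC(C)(C)OC(=O)[C@@H](C)[C@H](CC[Se]c1ccccc1)C(=O)N1[C@H](Cc2ccccc2)COC1=O
F9 | step 15 | tert-butyl (2S,3R,5E)-9-hydroxy-2,6-dimethyl-3-[(3E)-3-methyloct-3-en-7-yn-1-yl]non-5-enoate | CC(C)(C)OC(=O)[C@@H](C)[C@H](CC/C(C)=C/CCC#C)C/C=C(\C)CCCO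
F10 | step 15 | tert-butyl (2S,3R,5E)-2,6-dimethyl-3-[(3E)-3-methyloct-3-en-7-yn-1-yl]-9-oxonon-5-enoate | CC(C)(C)OC(=O)[C@@H](C)[C@H](CC/C(C)=C/CCC#C)C/C=C(\C)CCC=O
F11 | step 15 | tert-butyl (2S)-2-[(1R,3E,11E)-4,12-dimethyl-8-methylidene-7-[(triethylsilyl)oxy]cyclotetradeca-3,11-dien-1-yl]propanoate, C7 epimers | C=C1CC/C=C(C)/CC[C@@H]([C@H](C)C(=O)OC(C)(C)C)C/C=C(C)/CCC1O[Si](CC)(CC)CC
F12 | step 17 | tert-butyl (2S)-2-[(1R,3E,7S,11E)-7-hydroxy-4,12-dimethyl-8-methylidenecyclotetradeca-3,11-dien-1-yl]propanoate | C=C1CC/C=C(C)/CC[C@@H]([C@H](C)C(=O)OC(C)(C)C)C/C=C(C)/CC[C@@H]1O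
F13 | step 17 | (1R,3E,7R,11E)-ring 7-(4-nitrobenzoate) of 31 | C=C1CC/C=C(C)/CC[C@@H]([C@H](C)C(=O)OC(C)(C)C)C/C=C(C)/CC[C@H]1OC(=O)c1ccc(cc1)[N+](=O)[O-]
A1 | alternative 1 | (5R,6S)-9-[(tert-butyldiphenylsilyl)oxy]-3-ethenyl-6-methyl-6-[(triethylsilyl)oxy]non-1-en-5-ol | C=CC(C=C)C[C@@H](O)[C@@](C)(O[Si](CC)(CC)CC)CCCO[Si](c1ccccc1)(c1ccccc1)C(C)(C)C
A2 | alternative 1 | (3S,4S,6R)-6-[(2S)-5-[(tert-butyldiphenylsilyl)oxy]-2-[(triethylsilyl)oxy]pentan-2-yl]-4-ethenyl-3-methyloxan-2-one | C=C[C@@H]1C[C@@H](OC(=O)[C@H]1C)[C@@](C)(O[Si](CC)(CC)CC)CCCO[Si](c1ccccc1)(c1ccccc1)C(C)(C)C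
A3 | alternative 2 | seco keto aldehyde: C3 aldehyde, C4 methyl ketone, 7-O-tert-butyldimethylsilyl, 16-O-triethylsilyl (cembrane numbering) | CC(=O)CC[C@@H](O[Si](C)(C)C(C)(C)C)C(=C)CC/C=C(C)/CC[C@@H]([C@H](C)CO[Si](CC)(CC)CC)CC=O
A4 | alternative 2 | macrocyclic 3,4-diol, 7-O-tert-butyldimethylsilyl, 16-O-triethylsilyl | C=C1CC/C=C(C)/CC[C@@H]([C@H](C)CO[Si](CC)(CC)CC)C[C@@H](O)[C@@](C)(O)CC[C@H]1O[Si](C)(C)C(C)(C)C
A5 | alternative 3 | seco C9 allylic bromide C10 phenyl sulfone carrying the 16,3-lactone, 4-O-triethylsilyl and 7-O-tert-butyldimethylsilyl | O=S(=O)(c1ccccc1)C/C=C(C)/CC[C@@H]2C[C@@H](OC(=O)[C@H]2C)[C@@](C)(O[Si](CC)(CC)CC)CC[C@@H](O[Si](C)(C)C(C)(C)C)C(=C)CBr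
A6 | alternative 3 | macrocyclic C10 phenyl sulfone (C10 epimers) | C=C1CC(S(=O)(=O)c2ccccc2)/C=C(C)/CC[C@@H]2C[C@@H](OC(=O)[C@H]2C)[C@@](C)(O[Si](CC)(CC)CC)CC[C@H]1O[Si](C)(C)C(C)(C)C
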